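The route rests on cutting the cyclohexene shared by both phthalide halves, C6–C7–C4′–C3a′–C7a′–C7′ (phthalide numbering; primed atoms belong to the hydroxylated bicyclo[2.2.2]octene half), at C3a′–C4′ and C6–C7. The key step makes both bonds in one flask by a catalytic asymmetric Michael/Michael annulation: the doubly acylated C3a′ of an enone β-keto thioester adds to C4′ of a β,γ-unsaturated α-keto ester, and the keto ester α-carbon C7 then closes onto the enone carbon C6. It exploits that C7a′ can be a ketone, later carbonylated, and that C7 can carry the latent C7a/C1 keto ester. Aldol closures and two palladium steps complete both butylidene lactones.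

Key step: step 8

Remark: in step 8 whichever squaramide pseudoenantiomer delivers the nucleophile to the Re face of the β-carbon of 4 (giving C4′ R) is used; the sense is checked by a model reaction.

Step 1
Reactants: 1 3,3-diethoxypropan-1-ol
Product: 2 3,3-diethoxypropanal
Conditions: DMP, pyridine, CH2Cl2, 0 °C to rt
Reagents that add atoms: none
Why: Dess–Martin oxidation of the primary alcohol stops at the aldehyde, and the buffered anhydrous medium should leave the acetal intact.

Step 2
Reactants: 2 3,3-diethoxypropanal; 3 ethyl 2-oxo-3-(triphenyl-λ5-phosphanylidene)propanoate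
Product: 4 ethyl (E)-6,6-diethoxy-2-oxohex-3-enoate
Conditions: CH2Cl2, rt
Reagents that add atoms: none
Why: Wittig olefination with the acyl-stabilised ylide should give the E-configured β,γ-unsaturated α-keto ester under the usual thermodynamic control.

Step 3
Reactants: 5 δ-valerolactone
Product: 6 1-hydroxynonan-5-one
Conditions: n-BuLi (1.0 equiv), THF, −78 °C; then NH4Cl (aq)
Reagents that add atoms: n-butyllithium, [Li]CCCC
Why: At low temperature the organolithium adds once to the lactone and the lithium lactolate survives until the quench, so this acyl substitution should stop at the hydroxy ketone.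

Step 4
Reactants: 6 1-hydroxynonan-5-one
Product: 7 5-oxononanal
Conditions: DMP, pyridine, CH2Cl2, rt
Reagents that add atoms: none
Why: Dess–Martin oxidation acts on the primary alcohol of the open-chain tautomer (the cyclic lactol is tertiary and inert) and leaves the ketone untouched.

Step 5
Reactants: 8 2,2,6-trimethyl-4H-1,3-dioxin-4-one
Product: 9 diethyl [(2,2-dimethyl-4-oxo-4H-1,3-dioxin-6-yl)methyl]phosphonate
Conditions: LiN(i-Pr)2 (2.1 equiv), THF, −78 °C; ClP(O)(OEt)2, −78 to 0 °C
Reagents that add atoms: diethyl chlorophosphate, CCOP(=O)(Cl)OCC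
Why: γ-Deprotonation of the vinylogous ester gives the lithium dienolate, which is phosphorylated at its terminal carbon while the second equivalent of amide takes up the more acidic product proton (C-phosphorylation of a dienolate).

Step 6
Reactants: 9 diethyl [(2,2-dimethyl-4-oxo-4H-1,3-dioxin-6-yl)methyl]phosphonate
Product: 11 S-ethyl 4-(diethoxyphosphoryl)-3-oxobutanethioate, via acylketene 10 (not isolated)
Conditions: EtSH (1.2 equiv), PhMe, 110 °C, sealed tube
Reagents that add atoms: ethanethiol, CCS
Why: Thermal retro-[4+2] loss of acetone from the dioxinone gives an acylketene that the thiol traps at once (dioxinone thermolysis), and doing this before the enone exists avoids thia-Michael addition.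

Step 7
Reactants: 11 S-ethyl 4-(diethoxyphosphoryl)-3-oxobutanethioate; 7 5-oxononanal
Product: 12 S-ethyl (E)-3,9-dioxotridec-4-enethioate
Conditions: NaH (2.1 equiv), THF, 0 °C; then 7, 0 °C to rt
Reagents that add atoms: none
Why: The dianion reacts at its phosphonate carbon with the aldehyde, which is far more electrophilic than the ketone, and Horner–Wadsworth–Emmons olefination of this stabilised phosphonate should give the E-enone.

Step 8
Reactants: 4 ethyl (E)-6,6-diethoxy-2-oxohex-3-enoate; 12 S-ethyl (E)-3,9-dioxotridec-4-enethioate
Product: 14 cyclohexanone keto thioester, via Michael adduct 13 (not isolated)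
Conditions: quinine- or quinidine-derived 3,5-bis(trifluoromethyl)phenyl squaramide (10 mol%, pseudoenantiomer giving the C4′ R adduct), CH2Cl2, −20 °C, slow addition of 12; then Cs2CO3 (0.5 equiv), 0 °C to rt, same flask
Reagents that add atoms: none
Why: The amine of the squaramide deprotonates C3a′–H of 12 while its NH groups bind the 1,2-dicarbonyl of 4, so with the chosen pseudoenantiomer the enolate adds to the Re face of C4′ (adduct 13, C4′ R), and Cs2CO3 then generates the keto ester enolate whose α-carbon C7 adds to the enone carbon C6. The closest known reaction type is the double Michael (anionic formal [4+2]) annulation of Nazarov reagents with activated alkenes, combined with the organocatalytic addition of 1,3-dicarbonyl compounds to β,γ-unsaturated α-keto esters. The ring C6–C7–C4′–C3a′–C7a′–C7′ closes by a 6-endo-trig intramolecular Michael addition of an exocyclic enolate. C4′ is set by the catalyst, C6 by a chair transition state that places the C4′ and C6 side chains equatorial and therefore cis, and C7 should settle trans to both under the basic conditions (it is reset in step 9), while C3a′ stays enolisable and later becomes sp2. The step needs cross- over self-annulation of 12, secured by the higher electrophilicity of the hydrogen-bonded keto ester and by slow addition of 12, and C- over O-attack, secured because hemiketal formation is reversible whereas the ring closure is downhill.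

Step 9
Reactants: 14 cyclohexanone keto thioester
Product: 17 tricyclic β-keto thioester, via keto aldehyde 15 (not isolated), via bicyclic aldol 16 (not isolated)
Conditions: 2 M HCl (aq), THF, rt; then solvent switch, TsOH·H2O (0.2 equiv), PhMe, 80 °C
Reagents that add atoms: water, O
Why: Acetal hydrolysis frees the aldehyde, which undergoes intramolecular aldol addition from C7′ (the only α-carbon of the C7a′ ketone that can reach it through a six-membered boat) to close the bicyclo[2.2.2]octanone with the C6′ hydroxyl turned away from the C6 side chain and toward the carbonyl bridge; heating with acid then closes ring A by aldol condensation of the side-chain ketone (C3a) with the keto ester carbonyl (C7a), which on the bicycle is possible only cis, so the enolisable C7 should epimerise to the required configuration.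

Step 10
Reactants: 17 tricyclic β-keto thioester
Product: 18 enol triflate
Conditions: NaH (1.05 equiv), PhNTf2, THF, 0 °C to rt
Reagents that add atoms: N-phenylbis(trifluoromethanesulfonimide), O=S(=O)(N(c1ccccc1)S(=O)(=O)C(F)(F)F)C(F)(F)F
Why: One equivalent of hydride removes only the β-keto thioester proton, by far the most acidic, and the enolate is O-sulfonylated at the C7a′ oxygen by the mild triflimide, which should not touch the secondary alcohol (enol triflate formation from a β-dicarbonyl compound).

Step 11
Reactants: 18 enol triflate
Product: 19 methyl ester thioester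
Conditions: Pd(OAc)2 (5 mol%), dppp, CO (1 atm), MeOH (3 equiv), i-Pr2NEt or Et3N, DMF, 40 °C
Reagents that add atoms: carbon monoxide, [C-]#[O+]; methanol, CO
Why: Oxidative addition of zerovalent palladium into the vinyl triflate, CO insertion and methanolysis of the acylpalladium place the future C1′ carboxyl on C7a′ (alkoxycarbonylation of a vinyl triflate), while the thioester is inert to palladium in the absence of an organozinc.

Step 12
Reactants: 19 methyl ester thioester
Product: 20 bis(keto ester)
Conditions: n-BuZnBr (3 equiv), PdCl2(PPh3)2 (10 mol%), THF–PhMe, rt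
Reagents that add atoms: n-butylzinc bromide, CCCC[Zn]Br
Why: Fukuyama coupling, in which zerovalent palladium inserts into the acyl–sulfur bond and the mild organozinc transfers butyl, should convert the thioester into the C3′ butyl ketone without touching esters, ketones or the free hydroxyl.

Step 13
Reactants: 20 bis(keto ester)
Product: 22 target CNP0289078.1, via bis(keto acid) 21 (not isolated)
Conditions: LiOH, THF–H2O, 0 °C to rt; 1 M HCl to pH 2, extraction; crude with TsOH·H2O (0.1 equiv), PhMe, 4 Å MS, 60 °C
Reagents that add atoms: lithium hydroxide, [Li+].[OH-]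
Why: Saponification gives the two cis γ-keto acids, which close to hydroxybutenolides and lose water under acid to the conjugated butylidene lactones (dehydrative enol-lactonisation), the Z geometry being the thermodynamic one because the propyl group avoids the ring carbon next to C3 and C3′.

Compound list
1 | 3,3-diethoxypropan-1-ol | CCOC(CCO)OCC | starting material
2 | 3,3-diethoxypropanal | CCOC(CC=O)OCC | intermediate
3 | ethyl 2-oxo-3-(triphenyl-λ5-phosphanylidene)propanoate | CCOC(=O)C(=O)C=P(c1ccccc1)(c1ccccc1)c1ccccc1 | starting material
4 | ethyl (E)-6,6-diethoxy-2-oxohex-3-enoate | CCOC(=O)C(=O)/C=C/CC(OCC)OCC | intermediate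
5 | δ-valerolactone (oxan-2-one) | O=C1CCCCO1 | starting material
6 | 1-hydroxynonan-5-one | CCCCC(=O)CCCCO | intermediate
7 | 5-oxononanal | CCCCC(=O)CCCC=O | intermediate
8 | 2,2,6-trimethyl-4H-1,3-dioxin-4-one | CC1=CC(=O)OC(C)(C)O1 | starting material
9 | diethyl [(2,2-dimethyl-4-oxo-4H-1,3-dioxin-6-yl)methyl]phosphonate | CCOP(=O)(CC1=CC(=O)OC(C)(C)O1)OCC | intermediate
10 | acylketene, diethyl (2,4-dioxobut-3-en-1-yl)phosphonate (not isolated) | CCOP(=O)(CC(=O)C=C=O)OCC | intermediate
11 | S-ethyl 4-(diethoxyphosphoryl)-3-oxobutanethioate | CCOP(=O)(CC(=O)CC(=O)SCC)OCC | intermediate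
12 | S-ethyl (E)-3,9-dioxotridec-4-enethioate | CCCCC(=O)CCC/C=C/C(=O)CC(=O)SCC | intermediate
13 | Michael adduct, ethyl (4R,7E)-4-(2,2-diethoxyethyl)-5-[(ethylsulfanyl)carbonyl]-2,6,12-trioxohexadec-7-enoate, C5 epimers (not isolated) | CCCCC(=O)CCC/C=C/C(=O)C(C(=O)SCC)[C@H](CC(OCC)OCC)CC(=O)C(=O)OCC | intermediate
14 | cyclohexanone keto thioester, ethyl 2-[(1S,2R,6R)-2-(2,2-diethoxyethyl)-3-[(ethylsulfanyl)carbonyl]-4-oxo-6-(4-oxooctyl)cyclohexyl]-2-oxoacetate; C2 and C6 side chains cis, C1 group trans to both, C3 enolisable | CCCCC(=O)CCC[C@@H]1CC(=O)C(C(=O)SCC)[C@H](CC(OCC)OCC)[C@H]1C(=O)C(=O)OCC | intermediate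
15 | keto aldehyde, ethyl 2-[(1S,2R,6R)-3-[(ethylsulfanyl)carbonyl]-4-oxo-6-(4-oxooctyl)-2-(2-oxoethyl)cyclohexyl]-2-oxoacetate (not isolated) | CCCCC(=O)CCC[C@@H]1CC(=O)C(C(=O)SCC)[C@H](CC=O)[C@H]1C(=O)C(=O)OCC | intermediate
16 | bicyclic aldol (not isolated): 6-hydroxybicyclo[2.2.2]octan-2-one with the C7a′ ketone, C(=O)SEt on C3a′, C6′ hydroxyl syn to the ketone bridge, 4-oxooctyl chain on C6 facing the C5′–C6′ bridge and ethoxalyl group on C7 trans to that chain | CCCCC(=O)CCC[C@@H]1[C@H]3C(=O)C(C(=O)SCC)[C@H](C[C@@H]3O)[C@H]1C(=O)C(=O)OCC | intermediate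
17 | tricyclic β-keto thioester: as 16, but ring A closed cis across C6–C7 as a cyclohexene with CO2Et on C7a and the pentanoyl group on C3a | CCOC(=O)C2=C(C(=O)CCCC)CC[C@@H]1[C@H]3C(=O)C(C(=O)SCC)[C@H](C[C@@H]3O)[C@H]21 | intermediate
18 | enol triflate: as 17, with C7a′(OTf)=C3a′–C(=O)SEt | CCOC(=O)C2=C(C(=O)CCCC)CC[C@@H]1[C@H]3C(OS(=O)(=O)C(F)(F)F)=C(C(=O)SCC)[C@H](C[C@@H]3O)[C@H]21 | intermediate
19 | methyl ester thioester: as 18, with CO2Me on C7a′ in place of OTf | CCOC(=O)C2=C(C(=O)CCCC)CC[C@@H]1[C@H]3C(C(=O)OC)=C(C(=O)SCC)[C@H](C[C@@H]3O)[C@H]21 | intermediate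
20 | bis(keto ester): as 19, with a pentanoyl group on C3a′ in place of the thioester | CCOC(=O)C2=C(C(=O)CCCC)CC[C@@H]1[C@H]3C(C(=O)OC)=C(C(=O)CCCC)[C@H](C[C@@H]3O)[C@H]21 | intermediate
21 | bis(keto acid): as 20 with both esters hydrolysed; in equilibrium with its hydroxybutenolide forms (not isolated) | OC(=O)C2=C(C(=O)CCCC)CC[C@@H]1[C@H]3C(C(=O)O)=C(C(=O)CCCC)[C@H](C[C@@H]3O)[C@H]21 | intermediate
22 | CNP0289078.1, the (3Z,3′Z)-bis(butylidene) lactone dimer with the C6′ hydroxyl, linked C6–C7′ and C7–C4′ | CCC/C=C1\OC(=O)C2=C1CC[C@@H]1[C@H]3C4=C(/C(=C/CCC)OC4=O)[C@H](C[C@@H]3O)[C@H]21 | target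

Total step count: 13. Longest linear sequence: 9 steps (steps 3, 4, 7, 8, 9, 10, 11, 12, 13; the branch through steps 5 and 6 is equally long).

Steps most likely to fail

Step 8. What may go wrong: self-annulation of 12 may compete, and the first Michael addition may reverse under carbonate, eroding the configuration at C4′ before the ring closes. The fallback replaces Brønsted-base catalysis by a Lewis-acid, silyl-transfer manifold; it sets out from 12 and comes back at 14. Compound 12 is silylated with TBSOTf/Et3N (1.05 equiv, CH2Cl2, −78 °C) to the silyl dienol ether S-ethyl (2Z,4E)-3-[(tert-butyldimethylsilyl)oxy]-9-oxotrideca-2,4-dienethioate F1. Mukaiyama–Michael addition of F1 to 4 under Cu(OTf)2 and the t-Bu-bis(oxazoline) enantiomer that leads to the C4′ R series (divalent copper chelated by the 1,2-dicarbonyl of 4), followed by mild acid work-up, should give the open-chain adduct 13 as an isolated compound. Compound 13 is then cyclised on its own to 14 with Cs2CO3 in MeCN.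

Step 9. What may go wrong: the aldol equilibrium may rest with the open keto aldehyde or with a cyclic hemiacetal formed through the enol oxygen of the β-keto thioester; ring A may then condense first and lock C7 in the trans-fused series, which cannot form the bicycle. The fallback closes the bicycle by a vinylogous aldol after the β-dicarbonyl unit has been spent; it sets out from 14 and comes back at 19. Compound 14 is triflated (NaH, PhNTf2) to the monocyclic enol triflate F2 and methoxycarbonylated (Pd(OAc)2, dppp, CO, MeOH) to the monocyclic methyl ester thioester F3. PPTS in wet acetone frees the monocyclic aldehyde F4 while the ring A ketone stays idle. DBU then removes the γ-proton at C7′ (vinylogous to the thioester) while the keto ester is parked as its enolate, and the dienolate should close onto the aldehyde to give the bicyclo[2.2.2]octene with ring A still open F5. TsOH in toluene finally closes ring A to 19.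

Step 12. What may go wrong: insertion of palladium into the hindered, conjugated thioester may be slow, so protonolysis of the organozinc by the free hydroxyl or reduction to the aldehyde may take over. The fallback is a zinc-free, copper-assisted acyl transfer; it sets out from 19 and comes back at 20. Liebeskind–Srogl coupling of 19 with B-butyl-9-borabicyclo[3.3.1]nonane (from but-1-ene and 9-BBN) under Pd2(dba)3, tri(2-furyl)phosphine, copper thiophene-2-carboxylate (monovalent copper) and Cs2CO3 in THF should give 20 directly; no new isolated compound is made.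

Further compounds
F1 | step 8 | S-ethyl (2Z,4E)-3-[(tert-butyldimethylsilyl)oxy]-9-oxotrideca-2,4-dienethioate | CCCCC(=O)CCC/C=C/C(O[Si](C)(C)C(C)(C)C)=C/C(=O)SCC
F2 | step 9 | monocyclic enol triflate: 14 with C7a′(OTf)=C3a′–C(=O)SEt | CCCCC(=O)CCC[C@@H]1CC(OS(=O)(=O)C(F)(F)F)=C(C(=O)SCC)[C@H](CC(OCC)OCC)[C@H]1C(=O)C(=O)OCC
F3 | step 9 | monocyclic methyl ester thioester: F2 with CO2Me in place of OTf | CCCCC(=O)CCC[C@@H]1CC(C(=O)OC)=C(C(=O)SCC)[C@H](CC(OCC)OCC)[C@H]1C(=O)C(=O)OCC
F4 | step 9 | monocyclic aldehyde: F3 with the acetal hydrolysed | CCCCC(=O)CCC[C@@H]1CC(C(=O)OC)=C(C(=O)SCC)[C@H](CC=O)[C@H]1C(=O)C(=O)OCC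
F5 | step 9 | bicyclo[2.2.2]octene with ring A open: C7a′–CO2Me, C3a′–C(=O)SEt, C6′–OH, 4-oxooctyl on C6, ethoxalyl on C7 | CCCCC(=O)CCC[C@@H]1[C@H]3C(C(=O)OC)=C(C(=O)SCC)[C@H](C[C@@H]3O)[C@H]1C(=O)C(=O)OCC
F0 | step 12 | none | none
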